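## Retrosynthetic overview

1. The 3-methyltetronic acid ring is closed last, by Dieckmann condensation of the O-propanoyl derivative of an (R)-α-hydroxy ester that already carries the whole triene side chain.
2. The central E-olefin of the triene is cut by a Wittig disconnection into an (E)-allylic tributylphosphonium ylide (bis-furan half) and a (Z)-enal masked as a 6-hydroxy-dihydropyran lactol; the ring holds the Z-olefin.
3. The lactol, with the only stereocentre, comes in one step from 3-methylbut-2-enal and ethyl glyoxylate by an aminocatalytic dienamine oxa-[4+2] reaction.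
4. The bis-furan half comes from two bought furans: C2-selective Negishi coupling on 2,4-dibromofuran, Kumada coupling at C4, allylic oxidation, phosphonium salt.
5. Ring order: dihydropyran lactol first (step 1, opened again in step 6), tetronic acid last (step 7); the furan rings are bought.

Assumption: ethyl glyoxylate (toluene solution, cracked to the monomer before use), 2,4-dibromofuran and 3-(bromomethyl)furan are taken as catalogue chemicals; lactol 3 is carried as its anomer mixture; the (S)-configured aminocatalyst is taken to give the 2R lactol, to be confirmed on the first run (its mirror image is used if the sense is opposite).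

## Route

Step 1
Reactants: 1 3-methylbut-2-enal; 2 ethyl glyoxylate (ethyl 2-oxoacetate)
Product: 3 ethyl (2R)-6-hydroxy-4-methyl-3,6-dihydro-2H-pyran-2-carboxylate (anomer mixture)
Conditions: 2 (3 equiv), catalyst A (10 mol%) = 3-{[3,5-bis(trifluoromethyl)phenyl]amino}-4-{[(2S)-pyrrolidin-2-ylmethyl]amino}cyclobut-3-ene-1,2-dione, PhCO2H (10 mol%), CH2Cl2, 0 °C, 1 added over 8 h
Reagents that add atoms: none
Why: Proposed new method: the pyrrolidine nitrogen condenses with 1 to a dienamine (a 1-amino-3-methylbuta-1,3-diene) whose γ-carbon adds to the aldehyde of 2 while the squaramide N–H pair binds the 1,2-dicarbonyl of 2 and exposes its Re face, the alkoxide then closes onto the iminium carbon to a cyclic N,O-aminal (formal oxa-Diels–Alder reaction) that hydrolyses to lactol 3 and frees the catalyst, so the 2R centre and the ring-locked Z-olefin are set together; the closest known chemistry is the hydrogen-bond-directed dienamine oxa-[4+2]/vinylogous aldol reaction of γ-enolisable enals with activated ketones (isatins, α-keto esters, trifluoromethyl ketones), which has not been shown with a glyoxylate aldehyde as heterodienophile, and slow addition of 1 into excess 2 is meant to suppress enal self-condensation.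

Step 2
Reactants: 4 3-(bromomethyl)furan; 5 2,4-dibromofuran
Product: 7 4-bromo-2-(furan-3-ylmethyl)furan, via furan-3-ylmethylzinc bromide 6 (not isolated)
Conditions: Zn dust (1.5 equiv), LiCl, THF, 0 °C, slow addition of 4; then 5 (1.0 equiv), Pd(PPh3)4 (3 mol%), THF, 25 °C
Reagents that add atoms: none
Why: Negishi coupling in which zinc inserts into the furylmethyl C–Br bond and zerovalent palladium adds faster into the C2–Br bond next to the ring oxygen than into C4–Br, so only C2 is alkylated and the 4-bromide is kept for step 3.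

Step 3
Reactants: 7 4-bromo-2-(furan-3-ylmethyl)furan; 8 5-bromo-2-methylpent-2-ene
Product: 10 2-(furan-3-ylmethyl)-4-(4-methylpent-3-en-1-yl)furan, via 4-methylpent-3-enylmagnesium bromide 9 (not isolated)
Conditions: 8, Mg turnings, THF, 40 °C; then 7, NiCl2(dppp) (3 mol%; dppp = Ph2P(CH2)3PPh2), THF/Et2O, 0 → 35 °C
Reagents that add atoms: none
Why: Kumada–Corriu coupling, in which the divalent nickel precatalyst with its chelating diphosphine is reduced by the Grignard reagent and couples primary alkyl Grignard reagents with 3-bromofurans without β-hydride loss, the trisubstituted olefin being inert.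

Step 4
Reactants: 10 2-(furan-3-ylmethyl)-4-(4-methylpent-3-en-1-yl)furan
Product: 11 (2E)-5-[5-(furan-3-ylmethyl)furan-3-yl]-2-methylpent-2-en-1-ol
Conditions: SeO2 (0.4 equiv), t-BuOOH (2.5 equiv, decane solution), CH2Cl2, 0 °C → rt, stopped at about 70% conversion
Reagents that add atoms: selenium dioxide (O=[Se]=O); tert-butyl hydroperoxide (CC(C)(C)OO)
Why: Selenium dioxide allylic oxidation (ene reaction then [2,3]-sigmatropic shift) attacks the (E)-methyl group at the more substituted end of the trisubstituted olefin and so gives the (E)-allylic alcohol, while the furans and the diarylmethane CH2 do not undergo the ene step at room temperature.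

Step 5
Reactants: 11 (2E)-5-[5-(furan-3-ylmethyl)furan-3-yl]-2-methylpent-2-en-1-ol
Product: 13 tributyl{(2E)-5-[5-(furan-3-ylmethyl)furan-3-yl]-2-methylpent-2-en-1-yl}phosphonium methanesulfonate, via allylic mesylate 12 (not isolated)
Conditions: Ms2O (1.2 equiv), iPr2NEt (1.5 equiv), THF, −20 °C, 30 min; then PBu3 (1.3 equiv), −20 °C → rt; trituration with Et2O/hexane
Reagents that add atoms: methanesulfonic anhydride (CS(=O)(=O)OS(C)(=O)=O); tributylphosphine (CCCCP(CCCC)CCCC)
Why: O-mesylation then SN2 displacement by the strongly nucleophilic trialkylphosphine at the primary allylic carbon (phosphonium salt formation) proceeds in one pot without touching the E-olefin.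

Step 6
Reactants: 13 tributyl{(2E)-5-[5-(furan-3-ylmethyl)furan-3-yl]-2-methylpent-2-en-1-yl}phosphonium methanesulfonate; 3 ethyl (2R)-6-hydroxy-4-methyl-3,6-dihydro-2H-pyran-2-carboxylate
Product: 16 ethyl (2R,4Z,6E,8E)-11-[5-(furan-3-ylmethyl)furan-3-yl]-2-hydroxy-4,8-dimethylundeca-4,6,8-trienoate, via allylic phosphorus ylide 14 (not isolated), via ring-opened potassium alkoxide 15 (not isolated)
Conditions: 13, KN(SiMe3)2 (1.0 equiv), THF, −78 °C; 3 (1.3 equiv) pre-treated with KN(SiMe3)2 (1.3 equiv), THF, −78 °C, added by cannula; −78 → 0 °C, dark; H2O work-up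
Reagents that add atoms: none
Why: Wittig olefination of a lactol, in which the potassium lactolate opens to the (Z)-enal alkoxide 15 and its aldehyde reacts with the allylic tributylphosphonium ylide, a reagent class that gives E-dienes because oxaphosphetane formation is reversible, so the new 6,7-olefin is E, the 4Z olefin comes unchanged from the ring and the carbinol centre is not involved.

Step 7
Reactants: 16 ethyl (2R,4Z,6E,8E)-11-[5-(furan-3-ylmethyl)furan-3-yl]-2-hydroxy-4,8-dimethylundeca-4,6,8-trienoate
Product: 18 (5R)-5-{(2Z,4E,6E)-9-[5-(furan-3-ylmethyl)furan-3-yl]-2,6-dimethylnona-2,4,6-trien-1-yl}-4-hydroxy-3-methylfuran-2(5H)-one (CNP0176158.2), via O-propanoyl ester 17 (not isolated)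
Conditions: LiN(SiMe3)2 (1.05 equiv), THF, −78 °C; EtCOCl (1.05 equiv), −78 → −40 °C; then LiN(SiMe3)2 (2.3 equiv), −78 → −20 °C; cold 0.5 M HCl
Reagents that add atoms: propanoyl chloride (CCC(=O)Cl)
Why: O-acylation of the lithium alkoxide then Dieckmann (intramolecular Claisen) condensation of the propanoate enolate onto the ethyl ester closes the 3-methyltetronic acid, which forms as its lithium tetronate and is therefore not deprotonated at C5, so the R centre is kept.

## Compound list

1 | 3-methylbut-2-enal | CC(C)=CC=O | starting material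
2 | ethyl glyoxylate | CCOC(=O)C=O | starting material
3 | ethyl (2R)-6-hydroxy-4-methyl-3,6-dihydro-2H-pyran-2-carboxylate (anomer mixture) | CCOC(=O)[C@H]1CC(C)=CC(O)O1 | intermediate
4 | 3-(bromomethyl)furan | BrCc1ccoc1 | starting material
5 | 2,4-dibromofuran | Brc1coc(Br)c1 | starting material
6 | furan-3-ylmethylzinc bromide | Br[Zn]Cc1ccoc1 | intermediate
7 | 4-bromo-2-(furan-3-ylmethyl)furan | Brc1coc(Cc2ccoc2)c1 | intermediate
8 | 5-bromo-2-methylpent-2-ene | CC(C)=CCCBr | starting material
9 | 4-methylpent-3-enylmagnesium bromide | CC(C)=CCC[Mg]Br | intermediate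
10 | 2-(furan-3-ylmethyl)-4-(4-methylpent-3-en-1-yl)furan | CC(C)=CCCc1coc(Cc2ccoc2)c1 | intermediate
11 | (2E)-5-[5-(furan-3-ylmethyl)furan-3-yl]-2-methylpent-2-en-1-ol | OC/C(C)=C/CCc1coc(Cc2ccoc2)c1 | intermediate
12 | (2E)-5-[5-(furan-3-ylmethyl)furan-3-yl]-2-methylpent-2-en-1-yl methanesulfonate | CS(=O)(=O)OC/C(C)=C/CCc1coc(Cc2ccoc2)c1 | intermediate
13 | tributyl{(2E)-5-[5-(furan-3-ylmethyl)furan-3-yl]-2-methylpent-2-en-1-yl}phosphonium methanesulfonate | CCCC[P+](CCCC)(CCCC)C/C(C)=C/CCc1coc(Cc2ccoc2)c1.CS(=O)(=O)[O-] | intermediate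
14 | tributyl{(2E)-5-[5-(furan-3-ylmethyl)furan-3-yl]-2-methylpent-2-en-1-ylidene}phosphorane (ylide) | CCCC[P+](CCCC)(CCCC)[CH-]/C(C)=C/CCc1coc(Cc2ccoc2)c1 | intermediate
15 | potassium alkoxide of ethyl (2R,4Z)-2-hydroxy-4-methyl-6-oxohex-4-enoate (ring-opened form of 3) | CCOC(=O)[C@H]([O-])C\C(C)=C/C=O.[K+] | intermediate
16 | ethyl (2R,4Z,6E,8E)-11-[5-(furan-3-ylmethyl)furan-3-yl]-2-hydroxy-4,8-dimethylundeca-4,6,8-trienoate | CCOC(=O)[C@H](O)C\C(C)=C/C=C/C(C)=C/CCc1coc(Cc2ccoc2)c1 | intermediate
17 | ethyl (2R,4Z,6E,8E)-11-[5-(furan-3-ylmethyl)furan-3-yl]-4,8-dimethyl-2-(propanoyloxy)undeca-4,6,8-trienoate | CCOC(=O)[C@H](OC(=O)CC)C\C(C)=C/C=C/C(C)=C/CCc1coc(Cc2ccoc2)c1 | intermediate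
18 | (5R)-5-{(2Z,4E,6E)-9-[5-(furan-3-ylmethyl)furan-3-yl]-2,6-dimethylnona-2,4,6-trien-1-yl}-4-hydroxy-3-methylfuran-2(5H)-one | CC1=C(O)[C@@H](C\C(C)=C/C=C/C(C)=C/CCc2coc(Cc3ccoc3)c2)OC1=O | target

## Step count and risks

Total step count: 7. Longest linear sequence: 6 steps (steps 2 to 7); step 1 is a one-step branch that feeds step 6.

The three steps most likely to fail:

Step 1 (the proposed new reaction). Glyoxylate may condense with the amine catalyst, the enal may self-condense or react at its α-carbon, and the level and sense of enantiocontrol are untested. The fallback uses known chemistry, sets out from 2 and comes back at 3. An (S)-proline-derived prolinamide catalyses the direct aldol reaction of acetone with 2 (enamine attack on the Re face) to give ethyl (2R)-2-hydroxy-4-oxopentanoate F1. Heating F1 with ketenylidenetriphenylphosphorane (Ph3P=C=C=O) in toluene acylates the hydroxyl group and closes the ring by intramolecular Wittig reaction on the ketone, giving ethyl (2R)-4-methyl-6-oxo-3,6-dihydro-2H-pyran-2-carboxylate F2. Half-reduction of the lactone carbonyl of F2 with iBu2AlH (1.05 equiv, CH2Cl2, −78 °C), which reacts faster than the open-chain ester, gives lactol 3.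

Step 6 (Wittig on the lactol). The risks are incomplete E-selectivity at the new olefin, slow ring opening of the lactolate and Z → E drift of the enal. The fallback changes the olefination manifold to a Julia–Kocienski reaction; it sets out from 11 and comes back at 16. Mitsunobu reaction of 11 with 1-phenyl-1H-tetrazole-5-thiol (PPh3, diisopropyl azodicarboxylate) gives 5-{[(2E)-5-[5-(furan-3-ylmethyl)furan-3-yl]-2-methylpent-2-en-1-yl]sulfanyl}-1-phenyl-1H-tetrazole F6. Oxidation with H2O2 and catalytic (NH4)6Mo7O24 in EtOH gives 5-{[(2E)-5-[5-(furan-3-ylmethyl)furan-3-yl]-2-methylpent-2-en-1-yl]sulfonyl}-1-phenyl-1H-tetrazole F7. Deprotonation of F7 with KN(SiMe3)2 in 1,2-dimethoxyethane at −60 °C and addition of alkoxide 15 (made from 3 as in step 6) gives 16 after Smiles rearrangement and elimination.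

Step 4 (allylic oxidation). The risks are over-oxidation to the enal, attack at the other allylic positions and loss of the electron-rich furans. The fallback builds the allylic alcohol without any oxidation and replaces steps 3 and 4; it sets out from 7 and comes back at 11. Negishi coupling of 7 with (3-ethoxy-3-oxopropyl)zinc bromide (Pd(OAc)2, 2-dicyclohexylphosphino-2',6'-dimethoxybiphenyl, THF) gives ethyl 3-[5-(furan-3-ylmethyl)furan-3-yl]propanoate F3. Reduction with iBu2AlH (CH2Cl2, −78 °C) gives 3-[5-(furan-3-ylmethyl)furan-3-yl]propanal F4. Wittig reaction with ethyl 2-(triphenylphosphoranylidene)propanoate gives ethyl (2E)-5-[5-(furan-3-ylmethyl)furan-3-yl]-2-methylpent-2-enoate F5, and iBu2AlH (2.2 equiv) reduces F5 to 11.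

Further compounds
F1 | step 1 | ethyl (2R)-2-hydroxy-4-oxopentanoate | CCOC(=O)[C@H](O)CC(C)=O
F2 | step 1 | ethyl (2R)-4-methyl-6-oxo-3,6-dihydro-2H-pyran-2-carboxylate | CCOC(=O)[C@H]1CC(C)=CC(=O)O1
F3 | step 4 | ethyl 3-[5-(furan-3-ylmethyl)furan-3-yl]propanoate | CCOC(=O)CCc1coc(Cc2ccoc2)c1
F4 | step 4 | 3-[5-(furan-3-ylmethyl)furan-3-yl]propanal | O=CCCc1coc(Cc2ccoc2)c1
F5 | step 4 | ethyl (2E)-5-[5-(furan-3-ylmethyl)furan-3-yl]-2-methylpent-2-enoate | CCOC(=O)/C(C)=C/CCc1coc(Cc2ccoc2)c1
F6 | step 6 | 5-{[(2E)-5-[5-(furan-3-ylmethyl)furan-3-yl]-2-methylpent-2-en-1-yl]sulfanyl}-1-phenyl-1H-tetrazole | c1ccccc1-n1nnnc1SC/C(C)=C/CCc1coc(Cc2ccoc2)c1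
F7 | step 6 | 5-{[(2E)-5-[5-(furan-3-ylmethyl)furan-3-yl]-2-methylpent-2-en-1-yl]sulfonyl}-1-phenyl-1H-tetrazole | c1ccccc1-n1nnnc1S(=O)(=O)C/C(C)=C/CCc1coc(Cc2ccoc2)c1
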